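## The problem

Tomentodione P (20) is built from three ring systems. A trans-fused bicyclo[7.2.0]undecene (cyclobutane C1–C9–C10–C11 on the nine-membered ring C1 to C9, caryophyllane numbering) shares the single atom C8 with a dihydropyran, and that pyran is fused through the C1′=C6′ enol ether to a tetramethylcyclohexenedione derived from syncarpic acid. The molecule has five stereocentres (1R, 5S, 8S, 9S, 7′S) and a (Z)-C3=C4 alkene inside the medium ring. C1 and C9 are neighbours, and while C9 is α to a carbonyl group C1 fixes the trans arrangement by equilibration. C5 lies across a flexible ring and cannot be expected to follow from them, so it needs reagent control; C8 and C7′ arise together when the pyran is formed and are governed only by the shape of the nine-membered ring. The secondary allylic alcohol at C5, the cyclobutylcarbinyl positions C2 and C8 and the enol ether of the vinylogous ester all speak against strong acid or cationic conditions late in the route, and the medium ring invites transannular reactions. The carbocyclic difficulty is the nine-membered ring itself, which resists direct closure, together with the supply of the 4/9 bicycle as one enantiomer. The feature that opens a way in is that the two oxygenated ring carbons C5 and C8 are 1,4-related through C6–C7. At the ketone level C6 and C7 are both α-carbons, so the C6–C7 bond can be made by joining two enolate carbons, and in the open-chain form both are methyl groups of methyl ketones, for which enolisation is unambiguous.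

## Retrosynthesis

**Pyran.** The bonds C8–O and C13–C7′ of 20 are cut together in a retro-hetero-Diels–Alder sense. This gives dienol 16 and alkylidene trione 19, the Knoevenagel product of syncarpic acid (17) and 3-methylbutanal (18). The neighbouring option, building the pyran on a C8 ketone by acetylide addition, annulation and reduction, costs three steps and a protecting group. The cycloaddition removes fifteen carbons, two rings and two stereocentres at once. Forward, the heterodiene must prefer the 1,1-disubstituted C8=C13 alkene over C3=C4 and choose one face of it; the second demand is the less certain one.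

**Oxidation state at C5 and C8.** Dienol 16 is traced to dienone 15 by reduction at C5, and 15 to ene-dione 14 by exchange of the C8 methylene for oxygen. Methylenation before reduction is preferred to the reverse order: the single remaining carbonyl can then be reduced under reagent control, and a transannular hemiketal between a C5 hydroxyl and the C8 ketone never arises. The forward Wittig reaction must prefer the saturated C8 ketone to the conjugated C5 ketone.

**Nine-membered ring.** In 14 the C6–C7 bond is cut. Both halves stay in one molecule, diketone 11, in which C6 and C7 are the methyl groups of two methyl ketones. Unlike cuts at C4–C5 or C2–C3, this one needs no auxiliary functional group, because the two carbonyls that make the enolates are the oxygens the target carries at C5 and C8. The forward reaction is an oxidative union of two enolate carbons and must be made intramolecular. A silicon bridge between the enolate oxygens (13, from bis-enolate 12) turns the nine-membered closure into a seven-membered transition state.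

**Enone arm.** The C5 acetyl group of 11 is detached at C4–C5 (Stille coupling of vinyl iodide 9 through enol ether 10). C9 is then epimerised (9 from its cis isomer 8), and the C3=C4 alkene is cut to keto aldehyde 7. A vinyl iodide is preferred to a direct enone-forming olefination for three reasons: its (Z) geometry is set reliably, it is inert to the base that epimerises C9, and it lets the acetyl group enter without touching the C8 ketone.

**Cyclobutane side chains.** Keto aldehyde 7 is the ozonolysis product of bicyclic alkene 6, which comes from tertiary alcohol 5 and sulfoximine adduct 4. The five-membered ring acts as a temporary tether that places the C2–C3 arm and C8 cis on the cyclobutane. The sulfoximine serves both as resolving agent for ketone 3 and as the source of C7.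

**Cyclobutane.** Racemic ketone 3 is cut across the four-membered ring into cyclopent-2-en-1-one (1) and 2-methylpropene (2). The forward photocycloaddition must place the gem-dimethyl carbon on the former β-carbon (head-to-tail).

## Roads not taken

**Alternative 1:** The cut runs through the cyclobutane bond C1–C9 and the pyran bond C8–O. It leads back to eleven-membered dienone A1, which carries an allylic acetate at C1, a (Z)-C8=C9 alkene and the syncarpic unit on a side chain at C8. Forward, ionisation of the acetate would give the C1–C2–C3 allyl cation; the C8=C9 alkene would attack C1 across the ring, and the enol oxygen would capture the new C8 cation to give spiro-chromene A2 (C5 ketone, C2=C3 alkene).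
- Merits: one step would form the cyclobutane, the pyran and three stereocentres, and the syncarpic unit would enter early in a convergent way.
- Weak points: cation–alkene closure to a four-membered ring is the least favourable ring size and has no dependable laboratory counterpart. The allyl cation can also be attacked at C3, lose a proton or be trapped directly by the enol. A C8 cation next to a forming cyclobutane can ring-expand before oxygen arrives. The relative configuration of C1, C9 and C8 would rest on the conformation of an eleven-membered ring. A1 is itself a demanding macrocycle, and A2 still needs the alkene moved into the (Z)-C3=C4 position and the C5 ketone reduced.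
- Comparison: if the cascade worked it would build more structure per step than the chosen plan. The chosen plan sets against this a cyclobutane from a dependable photocycloaddition, a ring fusion secured by equilibration, and only one untested event, whose precursor 11 is reached in eight conventional steps.

**Alternative 2:** The cut is through C8–O and C7′–C1′, leading to tertiary propargylic alcohol A3 (C5 silyl ether) and 17. Forward, acid would ionise A3, 17 would attack the distal alkyne carbon to give an allene, tautomerisation would give a 1-oxatriene, and oxa-6π ring closure would give spiro 2H-pyran A4.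
- Merits: each event has close precedent and the regiochemistry is fixed. C8 is set in a reversible electrocyclisation, hence under thermodynamic control, and C7′ in a separate reduction, so the two centres can be addressed one at a time. In this respect it is better than the single cycloaddition of the chosen plan.
- Weak points: it needs a protected C5 alcohol and three operations (acetylide addition, annulation, reduction). The reduction must distinguish C13=C7′ from C3=C4, and acid meets an allylic silyl ether. It is also only an endgame: the nine-membered C8 ketone must still be made.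
- Comparison: the chosen plan sets against it a two-step, protecting-group-free endgame from 14. The annulation is kept in reserve as the fallback for step 12.

**Alternative 3:** The cut is through C5–C6 with re-formation of C3–C8. It leads to cis-fused bicyclo[3.2.0]heptan-2-ol A5, which carries a vinyl group on the carbinol carbon C8 and a (Z)-2-alkoxy-1-methylvinyl group on C3. Forward, the potassium alkoxide of A5 would undergo an anionic oxy-Cope rearrangement that expands the cyclopentane by four atoms to cis-fused (Z)-cyclononenone A6 (C5 PMB ether).
- Merits: no medium-ring closure is needed, the ring expansion type is well established, the same photoadduct 3 serves as starting point, and the alkene geometry and C5 come out of an ordered transition state. In reliability of the ring-forming event this road is stronger than the chosen one.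
- Weak points: A5 needs a stereodefined trisubstituted enol ether installed at C3 cis to the vinyl group, which takes several steps. The (Z) ring alkene and the C5 configuration depend on a boat-like transition state winning over a chair. A6 is the C9 epimer and must be equilibrated, and a PMB group must later be removed beside an allylic alcohol.
- Comparison: the chosen plan sets against it a precursor made by plain carbonyl chemistry, a trans ring fusion and (Z) alkene fixed before the ring closes, and C5 set by a chiral reagent, not relayed through a sigmatropic transition state.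

Key step: step 9

Remark: caryophyllane numbering is used for the terpenoid part (C13 is the methylene carbon on C8); C7′ bears the isobutyl group and C1′–C6′ are the ring carbons of the syncarpic unit; racemic 3 is drawn as the enantiomer that is carried on.

Step 1
Reactants: 1 cyclopent-2-en-1-one; 2 2-methylpropene
Product: 3 rac-(1R,5R)-6,6-dimethylbicyclo[3.2.0]heptan-2-one
Conditions: hν (350 nm, Pyrex), excess 2, CH2Cl2, −70 °C; removal of the 7,7-dimethyl regioisomer by distillation or chromatography
Reagents that add atoms: none
Why: Enone–alkene [2+2] photocycloaddition: the triplet enone adds through a 1,4-diradical, ring strain enforces the cis fusion (both centres formed together, racemic), and with a 1,1-dialkyl alkene the head-to-tail orientation with the gem-dimethyl carbon on the former β-carbon is the expected major one.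

Step 2
Reactants: 3 rac-(1R,5R)-6,6-dimethylbicyclo[3.2.0]heptan-2-one
Product: 4 (1R,2S,5R)-6,6-dimethyl-2-{[(S)-N-methyl-S-phenylsulfonimidoyl]methyl}bicyclo[3.2.0]heptan-2-ol
Conditions: (S)-N,S-dimethyl-S-phenylsulfoximine, n-BuLi, THF, −78 °C; then 3; NH4Cl; separation of the two diastereomers on SiO2
Reagents that add atoms: (S)-N,S-dimethyl-S-phenylsulfoximine, C[S@@](=O)(=NC)c1ccccc1
Why: 1,2-Addition of the α-lithiated sulfoximine to the ketone from the convex face (new centre C2: CH2S exo, OH endo); because the reagent is a single enantiomer, the two enantiomers of 3 give diastereomeric β-hydroxysulfoximines that can be separated, the established sulfoximine method for resolving ketones.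

Step 3
Reactants: 4 (1R,2S,5R)-6,6-dimethyl-2-{[(S)-N-methyl-S-phenylsulfonimidoyl]methyl}bicyclo[3.2.0]heptan-2-ol
Product: 5 (1R,2S,5R)-2,6,6-trimethylbicyclo[3.2.0]heptan-2-ol
Conditions: Raney Ni (W-2), EtOH, rt
Reagents that add atoms: none
Why: Raney Ni desulfurisation cleaves the C–S bond of the β-hydroxysulfoximine and leaves the methyl carbinol, so that the resolving group becomes the carbon that will be C7; no stereocentre is touched.

Step 4
Reactants: 5 (1R,2S,5R)-2,6,6-trimethylbicyclo[3.2.0]heptan-2-ol
Product: 6 (1R,5R)-2,6,6-trimethylbicyclo[3.2.0]hept-2-ene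
Conditions: POCl3, pyridine, 0 → 60 °C
Reagents that add atoms: none
Why: E2 dehydration of the tertiary alcohol through its dichlorophosphate: loss of the anti (exo) hydrogen of the ring CH2 gives the trisubstituted endocyclic alkene, elimination toward the bridgehead would put a trigonal carbon at the four/five ring fusion and is disfavoured, and the basic medium avoids a free cyclobutylcarbinyl cation.

Step 5
Reactants: 6 (1R,5R)-2,6,6-trimethylbicyclo[3.2.0]hept-2-ene
Product: 7 2-[(1R,4R)-4-acetyl-2,2-dimethylcyclobutyl]acetaldehyde
Conditions: O3, CH2Cl2, −78 °C; PPh3, −78 °C → rt; used at once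
Reagents that add atoms: ozone, [O-][O+]=O
Why: Ozonolysis with reductive work-up cleaves the only C=C bond; the five-membered ring opens to the acetyl group on C9 and the CH2CHO arm on C1, which stay cis because neither centre is touched.

Step 6
Reactants: 7 2-[(1R,4R)-4-acetyl-2,2-dimethylcyclobutyl]acetaldehyde
Product: 8 1-[(1R,2R)-2-[(2Z)-3-iodobut-2-en-1-yl]-3,3-dimethylcyclobutyl]ethan-1-one
Conditions: [Ph3PCH2CH3]I, n-BuLi, THF; I2, −78 °C; NaN(SiMe3)2, −20 °C; then 7, −78 °C
Reagents that add atoms: ethyltriphenylphosphonium iodide, CC[P+](c1ccccc1)(c1ccccc1)c1ccccc1.[I-]; iodine, II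
Why: Wittig olefination with (1-iodoethylidene)triphenylphosphorane made in situ (the iodoethylidene version of the Stork–Zhao olefination), which gives the (Z)-2-iodoalk-2-ene under kinetic control; at −78 °C the aldehyde reacts far faster than the methyl ketone.

Step 7
Reactants: 8 1-[(1R,2R)-2-[(2Z)-3-iodobut-2-en-1-yl]-3,3-dimethylcyclobutyl]ethan-1-one
Product: 9 1-[(1S,2R)-2-[(2Z)-3-iodobut-2-en-1-yl]-3,3-dimethylcyclobutyl]ethan-1-one
Conditions: NaOMe (cat.), MeOH, rt
Reagents that add atoms: none
Why: Base-mediated epimerisation at C9 through the ketone enolate under thermodynamic control: the trans-1,2-disubstituted cyclobutane is the more stable isomer and the non-acidic centre C1 dictates the outcome; at this stage the molecule holds neither an aldehyde nor a Michael acceptor that base could attack.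

Step 8
Reactants: 9 1-[(1S,2R)-2-[(2Z)-3-iodobut-2-en-1-yl]-3,3-dimethylcyclobutyl]ethan-1-one
Product: 11 (3Z)-5-[(1R,4S)-4-acetyl-2,2-dimethylcyclobutyl]-3-methylpent-3-en-2-one, via ethoxydiene 10 (not isolated)
Conditions: tributyl(1-ethoxyvinyl)stannane, Pd(PPh3)4 (5 mol%), CuI, DMF, 60 °C; then 1 M HCl, THF, 0 °C
Reagents that add atoms: tributyl(1-ethoxyvinyl)stannane, CCCC[Sn](CCCC)(CCCC)C(=C)OCC; water, O
Why: Stille coupling of the vinyl iodide with an acetyl anion equivalent proceeds with retention of the (Z) geometry, and brief aqueous acid hydrolyses the 2-ethoxydiene to the methyl ketone without isomerising the enone.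

Step 9
Reactants: 11 (3Z)-5-[(1R,4S)-4-acetyl-2,2-dimethylcyclobutyl]-3-methylpent-3-en-2-one
Product: 14 (1R,3Z,9S)-4,11,11-trimethylbicyclo[7.2.0]undec-3-ene-5,8-dione, via dilithium bis-enolate 12 (not isolated), via cyclic silyl bis-enol ether 13 (not isolated)
Conditions: LiN(i-Pr)2 (2.2 equiv), THF, −78 °C (11 added slowly); Me2SiCl2 (1.0 equiv), 0.005 M, −78 → 0 °C; solvent exchange to MeCN/EtCN; (NH4)2Ce(NO3)6 (2.2 equiv), NaHCO3, −30 °C
Reagents that add atoms: none
Why: Proposed new method: kinetic deprotonation removes one proton from each methyl group (C7 of the cyclobutyl ketone, C6 of the enone, the α′ position being preferred over γ-C2), and Me2SiCl2 at high dilution ties the two enolate oxygens into the ten-membered cyclic silyl bis-enol ether 13. Tetravalent cerium then oxidises the more electron-rich 2-silyloxydiene to a radical cation, which is attacked at its terminus C6 by C7 of the neighbouring enol ether; a second one-electron oxidation and loss of the silicon bridge give the 1,4-diketone. The closest known reactions are the oxidative coupling of acyclic silyl bis-enol ethers to 1,4-diketones with (NH4)2Ce(NO3)6 and the intramolecular oxidative coupling of ketone bis-enolates with divalent copper salts, neither of which has been used to close a medium carbocycle. The nine-membered ring is closed through a seven-membered transition state (C6–C5–O–Si–O–C8–C7, 7-endo with respect to the C7=C8 enol ether), which is the reason for routing the reaction through silicon and not oxidising the free bis-enolate. No stereocentre is formed, and C1, C9 and the (Z)-alkene are untouched because neither enolisation involves C9 or C2. The selectivity needed is C6–C7 bonding over attack of C7 at the other diene terminus C3 (six-membered ring) and over intermolecular coupling. The short O–Si–O bridge holds C6 and C7 within bonding distance while C3 is a substituted and more hindered position, and dilution during silylation keeps the bridge within one molecule.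

Step 10
Reactants: 14 (1R,3Z,9S)-4,11,11-trimethylbicyclo[7.2.0]undec-3-ene-5,8-dione
Product: 15 (1R,3Z,9S)-4,11,11-trimethyl-8-methylidenebicyclo[7.2.0]undec-3-en-5-one
Conditions: [Ph3PCH3]Br, KOt-Bu (1.1 equiv of ylide), THF, 0 °C → rt
Reagents that add atoms: methyltriphenylphosphonium bromide, C[P+](c1ccccc1)(c1ccccc1)c1ccccc1.[Br-]
Why: Wittig methylenation with a limiting amount of the non-stabilised ylide: the saturated C8 ketone is more electrophilic than the conjugated, α-methylated C5 enone carbonyl, a chemoselectivity known for ketone/enone pairs; C9 keeps the trans configuration, which is also the thermodynamic one.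

Step 11
Reactants: 15 (1R,3Z,9S)-4,11,11-trimethyl-8-methylidenebicyclo[7.2.0]undec-3-en-5-one
Product: 16 (1R,3Z,5S,9S)-4,11,11-trimethyl-8-methylidenebicyclo[7.2.0]undec-3-en-5-ol
Conditions: (R)-2-methyl-CBS-oxazaborolidine (20 mol%), catecholborane, toluene, −78 °C; MeOH, aq. NaOH work-up
Reagents that add atoms: none
Why: Corey–Bakshi–Shibata reduction: the oxazaborolidine binds the carbonyl oxygen anti to the larger α-methylalkenyl side and delivers hydride to the face that gives the 5S alcohol (reagent control by the R catalyst); catecholborane at −78 °C reduces 1,2 without hydroborating either alkene.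

Step 12
Reactants: 16 (1R,3Z,5S,9S)-4,11,11-trimethyl-8-methylidenebicyclo[7.2.0]undec-3-en-5-ol; 17 syncarpic acid; 18 3-methylbutanal
Product: 20 tomentodione P (1R,3Z,5S,8S,9S,7′S), via alkylidene trione 19 (not isolated)
Conditions: 17 (1.5 equiv), 18 (1.5 equiv), ethylenediammonium diacetate (cat.), 4 Å MS, toluene, 80 °C
Reagents that add atoms: none
Why: Domino Knoevenagel/hetero-Diels–Alder reaction: 17 and 18 condense to heterodiene 19, which adds with inverse electron demand to the more nucleophilic and less hindered 1,1-disubstituted C8=C13 alkene, oxygen to C8 and C7′ to C13. C8 and C7′ are set together by approach to the outer face of the exocyclic alkene and by the exo/endo orientation of the isobutyl group; this is plausibly how the natural product itself arises, so the (8S,7′S) isomer should be among the products, but its predominance is not secured and chromatographic separation from diastereomers is foreseen.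

## Compound list

1 | cyclopent-2-en-1-one | O=C1C=CCC1 | starting material
2 | 2-methylpropene | C=C(C)C | starting material
3 | rac-(1R,5R)-6,6-dimethylbicyclo[3.2.0]heptan-2-one (cis-fused, racemic; the enantiomer carried on is drawn) | O=C1CC[C@@H]2[C@H]1CC2(C)C | intermediate
4 | (1R,2S,5R)-6,6-dimethyl-2-{[(S)-N-methyl-S-phenylsulfonimidoyl]methyl}bicyclo[3.2.0]heptan-2-ol | O[C@@]1(C[S@@](=O)(=NC)c2ccccc2)CC[C@@H]3[C@H]1CC3(C)C | intermediate
5 | (1R,2S,5R)-2,6,6-trimethylbicyclo[3.2.0]heptan-2-ol (methyl exo, hydroxyl endo) | C[C@]1(O)CC[C@@H]2[C@H]1CC2(C)C | intermediate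
6 | (1R,5R)-2,6,6-trimethylbicyclo[3.2.0]hept-2-ene | CC1=CC[C@@H]2[C@H]1CC2(C)C | intermediate
7 | 2-[(1R,4R)-4-acetyl-2,2-dimethylcyclobutyl]acetaldehyde (cis) | O=CC[C@@H]1[C@@H](CC1(C)C)C(C)=O | intermediate
8 | 1-[(1R,2R)-2-[(2Z)-3-iodobut-2-en-1-yl]-3,3-dimethylcyclobutyl]ethan-1-one (cis) | C/C(I)=C/C[C@@H]1[C@@H](CC1(C)C)C(C)=O | intermediate
9 | 1-[(1S,2R)-2-[(2Z)-3-iodobut-2-en-1-yl]-3,3-dimethylcyclobutyl]ethan-1-one (trans) | C/C(I)=C/C[C@@H]1[C@H](CC1(C)C)C(C)=O | intermediate
10 | 1-[(1S,2R)-2-[(2Z)-4-ethoxy-3-methylpenta-2,4-dien-1-yl]-3,3-dimethylcyclobutyl]ethan-1-one | C=C(OCC)/C(C)=C\C[C@@H]1[C@H](CC1(C)C)C(C)=O | intermediate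
11 | (3Z)-5-[(1R,4S)-4-acetyl-2,2-dimethylcyclobutyl]-3-methylpent-3-en-2-one | C/C(C(C)=O)=C/C[C@@H]1[C@H](CC1(C)C)C(C)=O | intermediate
12 | dilithium (3Z)-5-[(1R,4S)-2,2-dimethyl-4-(1-oxidoethenyl)cyclobutyl]-3-methylpenta-1,3-dien-2-olate | [Li]OC(=C)/C(C)=C\C[C@@H]1[C@H](CC1(C)C)C(=C)O[Li] | intermediate
13 | (1S,7Z,10R)-4,4,7,11,11-pentamethyl-2,6-dimethylidene-3,5-dioxa-4-silabicyclo[8.2.0]dodec-7-ene (cyclic dimethylsilylene bis-enol ether of 11) | C[Si]1(C)OC(=C)/C(C)=C\C[C@@H]2[C@H](CC2(C)C)C(=C)O1 | intermediate
14 | (1R,3Z,9S)-4,11,11-trimethylbicyclo[7.2.0]undec-3-ene-5,8-dione | C/C1=C/C[C@@H]2[C@H](CC2(C)C)C(=O)CCC1=O | intermediate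
15 | (1R,3Z,9S)-4,11,11-trimethyl-8-methylidenebicyclo[7.2.0]undec-3-en-5-one | C/C1=C/C[C@@H]2[C@H](CC2(C)C)C(=C)CCC1=O | intermediate
16 | (1R,3Z,5S,9S)-4,11,11-trimethyl-8-methylidenebicyclo[7.2.0]undec-3-en-5-ol | C/C1=C/C[C@@H]2[C@H](CC2(C)C)C(=C)CC[C@@H]1O | intermediate
17 | syncarpic acid (2,2,4,4-tetramethylcyclohexane-1,3,5-trione) | CC1(C)C(=O)CC(=O)C(C)(C)C1=O | starting material
18 | 3-methylbutanal | CC(C)CC=O | starting material
19 | 2,2,4,4-tetramethyl-6-(3-methylbutylidene)cyclohexane-1,3,5-trione | CC(C)CC=C1C(=O)C(C)(C)C(=O)C(C)(C)C1=O | intermediate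
20 | tomentodione P (1R,3Z,5S,8S,9S,7′S): the C8 spiro dihydropyran of 16, with oxygen on C8, C13H2 and C7′H(isobutyl) in the pyran, fused at C1′=C6′ to the tetramethylcyclohexenedione | C/C1=C/C[C@@H]2[C@H](CC2(C)C)[C@]2(CC[C@@H]1O)C[C@H](CC(C)C)C1=C(O2)C(C)(C)C(=O)C(C)(C)C1=O | target

## Step count and least certain steps

Total step count: 12. Longest linear sequence: 12 steps (1 to 20); 17 and 18 enter in the last step.

**Step 9 (key step, proposed new method).** The silylation may link enolates of different molecules and fail to close the ten-membered ring, so that oxidation then couples intermolecularly. In the radical cation, C7 may also bond to the diene terminus C3 and give a six-membered ring. Fallback by known chemistry, from 9 back to 14: kinetic enolate allylation of the methyl ketone of 9 (LiN(i-Pr)2, allyl bromide) gives pentenone F1, which already holds the C6–C7 bond. OsO4/NaIO4 cleavage of the terminal alkene gives keto aldehyde F2. Nozaki–Hiyama–Kishi cyclisation (CrCl2, NiCl2 cat., DMSO, high dilution) closes the ring at C4–C5 to hydroxy ketone F3, and Dess–Martin oxidation gives 14.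

**Step 12.** The cycloaddition may show poor facial selectivity at C8=C13 and poor exo/endo selectivity at C7′, with a competing ene reaction and reversible O-alkylation of the C5 hydroxyl, so that the target is a minor component of a diastereomer mixture. Fallback, from 16 to 20, building the pyran stepwise:
- silylation (TBSCl, imidazole) to silyl ether F4;
- OsO4/NaIO4 cleavage of the less hindered 1,1-disubstituted alkene to ketone F5;
- addition of lithiated 4-methylpent-1-yne (n-BuLi, CeCl3) to propargylic alcohol F6;
- acid-catalysed annulation with 17 through allene, 1-oxatriene and oxa-6π closure to 2H-pyran F7, with C8 under thermodynamic control;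
- ionic hydrogenation of C13=C7′ (Et3SiH, CF3CO2H) to silyl ether F8;
- Bu4NF to give 20.

**Step 10.** The ylide may attack the enone carbonyl as well, or merely enolise the 1,4-diketone, so that mono-methylenation at C8 is not clean. Fallback, from 14 to 15, which inverts the order of events:
- NaBH4/CeCl3·7H2O reduces the enone carbonyl selectively to hydroxy ketone F3 (the compound also met in the fallback for step 9);
- TBSCl/imidazole traps the open form as silyl ether F9;
- Wittig methylenation gives diene F10;
- Bu4NF gives dienol F11 as a C5 epimer mixture;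
- MnO2 oxidation of the allylic alcohol gives 15.

**Step 11.** The catalyst preference may be opposed by the facial bias of the twisted medium-ring enone (mismatched pairing), which would erode the selectivity at C5. Fallback, from 15 to 16: NaBH4/CeCl3·7H2O under substrate control; if this gives the 5R alcohol F12, Mitsunobu inversion (PPh3, diisopropyl azodicarboxylate, 4-nitrobenzoic acid) gives the 5S ester F13, and K2CO3/MeOH gives 16.

**Step 4.** Elimination may go into the methyl group (exocyclic alkene, which ozonolysis would return to the ketone), or partial ionisation may trigger cyclobutylcarbinyl ring expansion. Fallback, from 4 to 6, which fixes the alkene position through an enolate: thermolysis of 4 (toluene, reflux) releases resolved ketone F14; LiN(i-Pr)2/PhNTf2 gives enol triflate F15 at the CH2 side; MeMgBr with Fe(acac)3 (cat.) gives 6.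

## Further compounds

F1 | step 9 | 1-[(1S,2R)-2-[(2Z)-3-iodobut-2-en-1-yl]-3,3-dimethylcyclobutyl]pent-4-en-1-one | C/C(I)=C/C[C@@H]1[C@H](CC1(C)C)C(=O)CCC=C
F2 | step 9 | 4-[(1S,2R)-2-[(2Z)-3-iodobut-2-en-1-yl]-3,3-dimethylcyclobutyl]-4-oxobutanal | C/C(I)=C/C[C@@H]1[C@H](CC1(C)C)C(=O)CCC=O
F3 | step 9 | (1R,3Z,9S)-5-hydroxy-4,11,11-trimethylbicyclo[7.2.0]undec-3-en-8-one (both C5 epimers) | C/C1=C/C[C@@H]2[C@H](CC2(C)C)C(=O)CCC1O
F4 | step 12 | tert-butyldimethyl{[(1R,3Z,5S,9S)-4,11,11-trimethyl-8-methylidenebicyclo[7.2.0]undec-3-en-5-yl]oxy}silane | C/C1=C/C[C@@H]2[C@H](CC2(C)C)C(=C)CC[C@@H]1O[Si](C)(C)C(C)(C)C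
F5 | step 12 | (1R,3Z,5S,9S)-5-[(tert-butyldimethylsilyl)oxy]-4,11,11-trimethylbicyclo[7.2.0]undec-3-en-8-one | C/C1=C/C[C@@H]2[C@H](CC2(C)C)C(=O)CC[C@@H]1O[Si](C)(C)C(C)(C)C
F6 | step 12 | (1R,3Z,5S,9S)-5-[(tert-butyldimethylsilyl)oxy]-4,11,11-trimethyl-8-(4-methylpent-1-yn-1-yl)bicyclo[7.2.0]undec-3-en-8-ol (either C8 epimer) | C/C1=C/C[C@@H]2[C@H](CC2(C)C)C(O)(C#CCC(C)C)CC[C@@H]1O[Si](C)(C)C(C)(C)C
F7 | step 12 | spiro 2H-pyran with C13=C7′ alkene, C5 tert-butyldimethylsilyl ether (8R) | C/C1=C/C[C@@H]2[C@H](CC2(C)C)[C@]2(CC[C@@H]1O[Si](C)(C)C(C)(C)C)C=C(CC(C)C)C1=C(O2)C(C)(C)C(=O)C(C)(C)C1=O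
F8 | step 12 | C5 tert-butyldimethylsilyl ether of tomentodione P | C/C1=C/C[C@@H]2[C@H](CC2(C)C)[C@]2(CC[C@@H]1O[Si](C)(C)C(C)(C)C)C[C@H](CC(C)C)C1=C(O2)C(C)(C)C(=O)C(C)(C)C1=O
F9 | step 10 | (1R,3Z,9S)-5-[(tert-butyldimethylsilyl)oxy]-4,11,11-trimethylbicyclo[7.2.0]undec-3-en-8-one (both C5 epimers) | C/C1=C/C[C@@H]2[C@H](CC2(C)C)C(=O)CCC1O[Si](C)(C)C(C)(C)C
F10 | step 10 | tert-butyldimethyl{[(1R,3Z,9S)-4,11,11-trimethyl-8-methylidenebicyclo[7.2.0]undec-3-en-5-yl]oxy}silane (both C5 epimers) | C/C1=C/C[C@@H]2[C@H](CC2(C)C)C(=C)CCC1O[Si](C)(C)C(C)(C)C
F11 | step 10 | (1R,3Z,9S)-4,11,11-trimethyl-8-methylidenebicyclo[7.2.0]undec-3-en-5-ol (both C5 epimers) | C/C1=C/C[C@@H]2[C@H](CC2(C)C)C(=C)CCC1O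
F12 | step 11 | (1R,3Z,5R,9S)-4,11,11-trimethyl-8-methylidenebicyclo[7.2.0]undec-3-en-5-ol | C/C1=C/C[C@@H]2[C@H](CC2(C)C)C(=C)CC[C@H]1O
F13 | step 11 | (1R,3Z,5S,9S)-4,11,11-trimethyl-8-methylidenebicyclo[7.2.0]undec-3-en-5-yl 4-nitrobenzoate | C/C1=C/C[C@@H]2[C@H](CC2(C)C)C(=C)CC[C@@H]1OC(=O)c3ccc(cc3)[N+](=O)[O-]
F14 | step 4 | (1R,5R)-6,6-dimethylbicyclo[3.2.0]heptan-2-one (single enantiomer) | O=C1CC[C@@H]2[C@H]1CC2(C)C
F15 | step 4 | (1R,5R)-6,6-dimethylbicyclo[3.2.0]hept-2-en-2-yl trifluoromethanesulfonate | O=S(=O)(OC1=CC[C@@H]2[C@H]1CC2(C)C)C(F)(F)F
A1 | alternative 1 | eleven-membered dienone with C1 acetate (either C1 epimer), (2E)- and (8Z)-alkenes, C4 methyl, C5 ketone and the syncarpic enol side chain on C8 | C[C@@H]1/C=C/C(OC(C)=O)C(C)(C)C/C=C(\C[C@H](CC(C)C)C2=C(O)C(C)(C)C(=O)C(C)(C)C2=O)CCC1=O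
A2 | alternative 1 | spiro-chromene with C5 ketone and (E)-C2=C3 alkene | C[C@@H]1/C=C/[C@@H]2[C@H](CC2(C)C)[C@]2(CCC1=O)C[C@H](CC(C)C)C1=C(O2)C(C)(C)C(=O)C(C)(C)C1=O
A3 | alternative 2 | C8 tertiary propargylic alcohol, C5 tert-butyldimethylsilyl ether (either C8 epimer) | C/C1=C/C[C@@H]2[C@H](CC2(C)C)C(O)(C#CCC(C)C)CC[C@@H]1O[Si](C)(C)C(C)(C)C
A4 | alternative 2 | spiro 2H-pyran with C13=C7′ alkene, C5 tert-butyldimethylsilyl ether | C/C1=C/C[C@@H]2[C@H](CC2(C)C)[C@]2(CC[C@@H]1O[Si](C)(C)C(C)(C)C)C=C(CC(C)C)C1=C(O2)C(C)(C)C(=O)C(C)(C)C1=O
A5 | alternative 3 | cis-fused 6,6-dimethyl-2-vinylbicyclo[3.2.0]heptan-2-ol with a (Z)-2-[(4-methoxybenzyl)oxy]-1-methylvinyl group on the adjacent ring CH, both alkenyl groups exo | C=C[C@]1(O)[C@H](/C(C)=C\OCc3ccc(OC)cc3)C[C@@H]2[C@H]1CC2(C)C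
A6 | alternative 3 | cis-fused (Z)-cyclononenone, C5 4-methoxybenzyl ether | C/C1=C/C[C@@H]2[C@@H](CC2(C)C)C(=O)CC[C@@H]1OCc3ccc(OC)cc3
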